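**Strategy.** The route rests on opening the 1,4-dioxane ring at the aryl C8a–O1 bond and tracing the C2 carbinol back to a ketone. In that ketone C3, which carries the 3,5-dihydroxyphenyl ring and is bonded to O4 (the oxygen para to the styryl carbon C7), is a benzylic C–H next to the C2 carbonyl, so its configuration is mobile. One ruthenium-catalysed asymmetric transfer hydrogenation should therefore convert the racemate into a single threo (1R,2R) alcohol, setting C2 and C3 together. The precursor is a racemic, MOM-protected α-(4-bromo-2-iodophenoxy)deoxybenzoin built by ketone α-arylation, α-bromination and phenol alkylation. Copper-catalysed aryl–oxygen closure, a Heck coupling and acid deprotection finish the synthesis.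

Key step: step 6

Assumption: the dihydrobenzodioxine is numbered O1–C2–C3–O4 with the styryl group on C7, MOM is methoxymethyl, and the sense of induction of the (S,S)-catalyst is taken from its behaviour with racemic benzoin.

Step 1
Reactants: 1 3',4'-dihydroxyacetophenone
Product: 2 3',4'-bis(methoxymethoxy)acetophenone
Conditions: MOMCl, i-Pr2NEt, CH2Cl2, 0 °C to rt
Reagents that add atoms: chloromethyl methyl ether (MOMCl), COCCl
Why: Williamson-type O-alkylation of both phenols by the very reactive α-chloro ether, under a hindered amine that does not enolise the methyl ketone, should give a bis-acetal that is inert to every basic and metal-catalysed step that follows.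

Step 2
Reactants: 3 5-bromoresorcinol
Product: 4 1-bromo-3,5-bis(methoxymethoxy)benzene
Conditions: MOMCl, i-Pr2NEt, CH2Cl2, 0 °C to rt
Reagents that add atoms: chloromethyl methyl ether (MOMCl), COCCl
Why: The same Williamson-type acetal formation on both phenols should proceed cleanly, the aryl bromide being a spectator.

Step 3
Reactants: 2 3',4'-bis(methoxymethoxy)acetophenone (slight excess); 4 1-bromo-3,5-bis(methoxymethoxy)benzene
Product: 5 1-[3,4-bis(methoxymethoxy)phenyl]-2-[3,5-bis(methoxymethoxy)phenyl]ethanone
Conditions: Pd2(dba)3, Xantphos, NaOt-Bu, THF, 70 °C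
Reagents that add atoms: none
Why: Palladium-catalysed ketone α-arylation (oxidative addition of the aryl bromide to zerovalent palladium, enolate binding, C–C reductive elimination promoted by the wide-bite-angle diphosphine) should stop at monoarylation, because the product is held as its more hindered and less reactive enolate.

Step 4
Reactants: 5 1-[3,4-bis(methoxymethoxy)phenyl]-2-[3,5-bis(methoxymethoxy)phenyl]ethanone
Product: 7 racemic 2-bromo-1-[3,4-bis(methoxymethoxy)phenyl]-2-[3,5-bis(methoxymethoxy)phenyl]ethanone, via trimethylsilyl enol ether 6 (not isolated)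
Conditions: LiN(SiMe3)2, Me3SiCl, THF, –78 °C; then NBS (1.0 equiv), THF, –78 °C
Reagents that add atoms: N-bromosuccinimide (NBS), O=C1CCC(=O)N1Br; chlorotrimethylsilane (its silyl group is present in 6 only), C[Si](C)(C)Cl
Why: Deprotonation at the only enolisable position and O-silylation give an enol ether far more nucleophilic than the alkoxy-substituted rings, so one equivalent of NBS at low temperature should brominate only the α-carbon (silyl enol ether halogenation) without releasing HBr that could attack the MOM acetals.

Step 5
Reactants: 7 racemic 2-bromo-1-[3,4-bis(methoxymethoxy)phenyl]-2-[3,5-bis(methoxymethoxy)phenyl]ethanone; 8 4-bromo-2-iodophenol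
Product: 9 racemic 2-(4-bromo-2-iodophenoxy)-1-[3,4-bis(methoxymethoxy)phenyl]-2-[3,5-bis(methoxymethoxy)phenyl]ethanone
Conditions: K2CO3, acetone, rt
Reagents that add atoms: none
Why: Williamson ether synthesis by SN2 displacement of the doubly activated (α-keto, benzylic) bromide should be fast at room temperature, and since the only phenolic oxygen sits para to bromine, that oxygen becomes O4 and the bromine ends at C7 of the later ring.

Step 6
Reactants: 9 racemic 2-(4-bromo-2-iodophenoxy)-1-[3,4-bis(methoxymethoxy)phenyl]-2-[3,5-bis(methoxymethoxy)phenyl]ethanone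
Product: 10 (1R,2R)-2-(4-bromo-2-iodophenoxy)-1-[3,4-bis(methoxymethoxy)phenyl]-2-[3,5-bis(methoxymethoxy)phenyl]ethan-1-ol (threo)
Conditions: RuCl(p-cymene)[(S,S)-TsDPEN] (2 mol%), HCO2H/Et3N, DMF, 40 °C
Reagents that add atoms: none
Why: Triethylamine reversibly enolises the ketone at the aryloxy-bearing carbon, whose C–H is activated by the carbonyl, the aryl ring and the oxygen, so the two enantiomers of 9 should interconvert faster than either is reduced, while the 18-electron ruthenium hydride formed from formate delivers hydride from Ru and a proton from the ligand NH to the carbonyl in a concerted outer-sphere six-membered transition state (Noyori–Ikariya asymmetric transfer hydrogenation). The closest known reaction is the dynamic kinetic reduction of racemic benzoin to (R,R)-hydrobenzoin with the same (S,S)-catalyst, and of related α-heteroatom-substituted aryl ketones. No ring is closed in this step; the dioxane ring forms in step 7. The carbinol centre (future C2) is controlled by the (S,S)-TsDPEN ligand, which places the ketone aryl ring under the η6-cymene and should give the R configuration as with benzoin; the neighbouring centre (future C3) is set by dynamic selection, because only the R ketone can accept hydride with its aryloxy group anti to the incoming hydride and its hydrogen, not its aryl group, toward the catalyst (Felkin–Anh polar arrangement), which leads to the threo alcohol. The step needs carbonyl-face selectivity and discrimination between two rapidly equilibrating ketone enantiomers; the first is secured by the aryl ketone motif, the second by the acidity of the α-C–H and the stereoelectronic bias of the α-aryloxy group. The aryl halides and MOM acetals are inert to these conditions.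

Step 7
Reactants: 10 (1R,2R)-2-(4-bromo-2-iodophenoxy)-1-[3,4-bis(methoxymethoxy)phenyl]-2-[3,5-bis(methoxymethoxy)phenyl]ethan-1-ol
Product: 11 (2R,3R)-7-bromo-2-[3,4-bis(methoxymethoxy)phenyl]-3-[3,5-bis(methoxymethoxy)phenyl]-2,3-dihydro-1,4-benzodioxine
Conditions: CuI, 3,4,7,8-tetramethyl-1,10-phenanthroline, Cs2CO3, toluene, 90 °C
Reagents that add atoms: none
Why: Intramolecular Ullmann-type O-arylation, in which the alkoxide on monovalent copper displaces iodide at the ortho carbon much faster than it could engage the C–Br bond, should close the six-membered ring through the aryl C8a–O1 bond only, so neither sp3 C–O bond is touched and both stereocentres pass with retention into the trans ring.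

Step 8
Reactants: 12 3,5-dihydroxybenzaldehyde
Product: 13 3,5-bis(methoxymethoxy)benzaldehyde
Conditions: MOMCl, i-Pr2NEt, CH2Cl2, 0 °C to rt
Reagents that add atoms: chloromethyl methyl ether (MOMCl), COCCl
Why: Williamson-type acetal formation on both phenols should leave the aldehyde untouched under the non-nucleophilic amine base.

Step 9
Reactants: 13 3,5-bis(methoxymethoxy)benzaldehyde
Product: 14 3,5-bis(methoxymethoxy)styrene
Conditions: Ph3PCH3Br, KOt-Bu, THF, 0 °C to rt
Reagents that add atoms: methyltriphenylphosphonium bromide, C[P+](c1ccccc1)(c1ccccc1)c1ccccc1.[Br-]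
Why: Wittig methylenation of the non-enolisable aryl aldehyde by the unstabilised ylide should be fast, and the MOM acetals are stable to the alkoxide base.

Step 10
Reactants: 11 (2R,3R)-7-bromo-2-[3,4-bis(methoxymethoxy)phenyl]-3-[3,5-bis(methoxymethoxy)phenyl]-2,3-dihydro-1,4-benzodioxine; 14 3,5-bis(methoxymethoxy)styrene
Product: 15 hexa-O-MOM cassigarol E, (2R,3R)-2-[3,4-bis(methoxymethoxy)phenyl]-3-[3,5-bis(methoxymethoxy)phenyl]-7-[(E)-2-[3,5-bis(methoxymethoxy)phenyl]ethenyl]-2,3-dihydro-1,4-benzodioxine
Conditions: Pd(OAc)2, [HP(t-Bu)3]BF4, Cy2NMe, dioxane, 80 °C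
Reagents that add atoms: none
Why: Mizoroki–Heck reaction (oxidative addition of zerovalent palladium into the C–Br bond, syn insertion at the terminal alkene carbon, syn β-hydride elimination) should give the E-stilbene, and the bulky electron-rich phosphine allows a temperature at which the benzylic ethers of the dioxane ring are untouched.

Step 11
Reactants: 15 hexa-O-MOM cassigarol E
Product: 16 cassigarol E, (2R,3R)-2-(3,4-dihydroxyphenyl)-3-(3,5-dihydroxyphenyl)-7-[(E)-2-(3,5-dihydroxyphenyl)ethenyl]-2,3-dihydro-1,4-benzodioxine
Conditions: HCl (1.25 M in MeOH), MeOH/THF, 40 °C, argon, dark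
Reagents that add atoms: none
Why: Acid-catalysed transacetalisation should move all six methoxymethyl groups to methanol, which also traps the formaldehyde equivalent away from the resorcinol rings; C3 cannot ionise (only meta oxygens on its aryl ring), and C2, the one centre that could open reversibly, already has the thermodynamically preferred trans arrangement.

**Compound list**

1 | 3',4'-dihydroxyacetophenone | CC(=O)c1ccc(O)c(O)c1 | starting material
2 | 3',4'-bis(methoxymethoxy)acetophenone | CC(=O)c1ccc(OCOC)c(OCOC)c1 | intermediate
3 | 5-bromoresorcinol | Oc1cc(O)cc(Br)c1 | starting material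
4 | 1-bromo-3,5-bis(methoxymethoxy)benzene | COCOc1cc(Br)cc(OCOC)c1 | intermediate
5 | 1-[3,4-bis(methoxymethoxy)phenyl]-2-[3,5-bis(methoxymethoxy)phenyl]ethanone | O=C(Cc1cc(OCOC)cc(OCOC)c1)c1ccc(OCOC)c(OCOC)c1 | intermediate
6 | (Z)-trimethylsilyl enol ether of 5 | C[Si](C)(C)O/C(=C\c1cc(OCOC)cc(OCOC)c1)c1ccc(OCOC)c(OCOC)c1 | intermediate (not isolated)
7 | racemic 2-bromo-1-[3,4-bis(methoxymethoxy)phenyl]-2-[3,5-bis(methoxymethoxy)phenyl]ethanone | O=C(C(Br)c1cc(OCOC)cc(OCOC)c1)c1ccc(OCOC)c(OCOC)c1 | intermediate
8 | 4-bromo-2-iodophenol | Oc1ccc(Br)cc1I | starting material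
9 | racemic 2-(4-bromo-2-iodophenoxy)-1-[3,4-bis(methoxymethoxy)phenyl]-2-[3,5-bis(methoxymethoxy)phenyl]ethanone | O=C(c1ccc(OCOC)c(OCOC)c1)C(Oc1ccc(Br)cc1I)c1cc(OCOC)cc(OCOC)c1 | intermediate
10 | (1R,2R)-2-(4-bromo-2-iodophenoxy)-1-[3,4-bis(methoxymethoxy)phenyl]-2-[3,5-bis(methoxymethoxy)phenyl]ethan-1-ol | O[C@H](c1ccc(OCOC)c(OCOC)c1)[C@@H](c1cc(OCOC)cc(OCOC)c1)Oc1ccc(Br)cc1I | intermediate
11 | (2R,3R)-7-bromo-2-[3,4-bis(methoxymethoxy)phenyl]-3-[3,5-bis(methoxymethoxy)phenyl]-2,3-dihydro-1,4-benzodioxine | Brc1ccc2c(c1)O[C@H](c1ccc(OCOC)c(OCOC)c1)[C@@H](c1cc(OCOC)cc(OCOC)c1)O2 | intermediate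
12 | 3,5-dihydroxybenzaldehyde | O=Cc1cc(O)cc(O)c1 | starting material
13 | 3,5-bis(methoxymethoxy)benzaldehyde | O=Cc1cc(OCOC)cc(OCOC)c1 | intermediate
14 | 3,5-bis(methoxymethoxy)styrene | C=Cc1cc(OCOC)cc(OCOC)c1 | intermediate
15 | hexa-O-MOM cassigarol E | COCOc1cc(OCOC)cc(/C=C/c2ccc3c(c2)O[C@H](c2ccc(OCOC)c(OCOC)c2)[C@@H](c2cc(OCOC)cc(OCOC)c2)O3)c1 | intermediate
16 | cassigarol E | Oc1cc(O)cc(/C=C/c2ccc3c(c2)O[C@H](c2ccc(O)c(O)c2)[C@@H](c2cc(O)cc(O)c2)O3)c1 | target

**Totals.** Total step count: 11. Longest linear sequence: 8 steps (steps 1, 3, 4, 5, 6, 7, 10, 11).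

**Steps most likely to fail**

Step 6. Enolisation may be slower than reduction, or the catalyst may not discriminate well between the two ketone enantiomers. Either would give a mixture of threo and erythro alcohols whose aryloxy-bearing centres are opposite, which no later step can correct. The fallback sets out from 9 and gives up catalyst control of that centre. Non-chelating Felkin-controlled reduction with LiBH(s-Bu)3 in THF at –78 °C should give the racemic threo alcohol F1. This is resolved by preparative chromatography on a chiral stationary phase (cellulose tris(3,5-dimethylphenylcarbamate)). The (1R,2R) enantiomer is 10, where the route resumes at step 7.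

Step 7. The hindered secondary alkoxide may expel the neighbouring aryloxide (epoxide formation), or lose a β-hydride at copper, before the aryl–oxygen bond forms. The fallback sets out from 10 and closes the ring at the benzylic carbon instead. Selective iodine–magnesium exchange with i-PrMgCl·LiCl (2.2 equiv, THF, –20 °C; the first equivalent deprotonates the alcohol, and C–Br is untouched), quenched with 2-isopropoxy-4,4,5,5-tetramethyl-1,3,2-dioxaborolane, gives the pinacol boronate F2. Oxidation with NaBO3·4H2O in THF/water gives the catechol monoether F3. Catalytic camphorsulfonic acid in CH2Cl2 then ionises the para-alkoxybenzylic alcohol, and capture of the cation by the new phenol under thermodynamic control should give the trans ring with C3 untouched, which is 11.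

Step 4. Electrophilic bromination of the very electron-rich 3,5-dialkoxyphenyl ring, or double bromination at the α-carbon, may compete. The fallback sets out from 5 and avoids electrophilic halogen altogether. Regitz diazo transfer (p-acetamidobenzenesulfonyl azide, DBU, MeCN) gives the α-diazo ketone F4. Rh2(OAc)4-catalysed carbene O–H insertion into phenol 8 (CH2Cl2, rt) then delivers the aryl ether 9 directly, bypassing 7.

**Further compounds**

F1 | step 6 | racemic threo 2-(4-bromo-2-iodophenoxy)-1-[3,4-bis(methoxymethoxy)phenyl]-2-[3,5-bis(methoxymethoxy)phenyl]ethan-1-ol (1:1 mixture of the 1R,2R and 1S,2S enantiomers) | O[C@H](c1ccc(OCOC)c(OCOC)c1)[C@@H](c1cc(OCOC)cc(OCOC)c1)Oc1ccc(Br)cc1I.O[C@@H](c1ccc(OCOC)c(OCOC)c1)[C@H](c1cc(OCOC)cc(OCOC)c1)Oc1ccc(Br)cc1I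
F2 | step 7 | (1R,2R)-2-[4-bromo-2-(4,4,5,5-tetramethyl-1,3,2-dioxaborolan-2-yl)phenoxy]-1-[3,4-bis(methoxymethoxy)phenyl]-2-[3,5-bis(methoxymethoxy)phenyl]ethan-1-ol | O[C@H](c1ccc(OCOC)c(OCOC)c1)[C@@H](c1cc(OCOC)cc(OCOC)c1)Oc1ccc(Br)cc1B1OC(C)(C)C(C)(C)O1
F3 | step 7 | (1R,2R)-2-(4-bromo-2-hydroxyphenoxy)-1-[3,4-bis(methoxymethoxy)phenyl]-2-[3,5-bis(methoxymethoxy)phenyl]ethan-1-ol | O[C@H](c1ccc(OCOC)c(OCOC)c1)[C@@H](c1cc(OCOC)cc(OCOC)c1)Oc1ccc(Br)cc1O
F4 | step 4 | 2-diazo-1-[3,4-bis(methoxymethoxy)phenyl]-2-[3,5-bis(methoxymethoxy)phenyl]ethanone | O=C(C(=[N+]=[N-])c1cc(OCOC)cc(OCOC)c1)c1ccc(OCOC)c(OCOC)c1
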